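**Plan**

1. Ring numbered C1–C14: C1 carries CH2OH, alkenes C1=C2 (E), C5=C6 (Z), C11=C12 (E), and C8 is the only stereocentre (R). The side chain is C1'–C7', bonded through C2'. The retrosynthesis cuts C1=C2 (ring), C8–C2' (ring methine to side-chain alkene carbon) and C7–C8.
2. Enabling feature: C8 is a ring CH between two CH2 groups (C7, C9) and is bonded to the methyl-bearing sp2 carbon C2' of a trisubstituted alkene. This is the retron of a boron 1,2-metallate shift of a secondary alkyl group onto a 1-methylalkenyl carbon. Both carbons are used as nucleophiles (C8–B and C2'–Li) and are united on boron with iodine as oxidant; the C8–B bond is a temporary bond that fixes the stereocentre and is lost in the same step.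
3. Forward order: neryl acetate gives a (Z)-allylboronate (ring C2–C7); pent-4-yn-1-ol gives an (E)-alkenyl TIB ester (ring C8–C14). Lithiation–borylation joins C7–C8 and leaves C8–Bpin. The iodine-induced coupling with the C8 alkenyllithium joins C8–C2'. Phosphonoacetate adds C1, an intramolecular olefination closes the only ring at C1=C2, and ester reduction ends the route.
4. Stereochemistry: C8 comes from (−)-sparteine-controlled deprotonation (reagent control) and is carried through two stereospecific 1,2-shifts (inversion, then retention). C5=C6 (Z) comes from nerol, C11=C12 (E) from syn-methylalumination, C2'=C3' (E) from the Z iodide by anti-migration/anti-elimination, and C1=C2 from the E-selective phosphonate olefination.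

Key step: step 11

Remark: the phosphonate-bearing carbon made in step 14 forms as both epimers and is removed in step 16; the oxirane carbon made in step 1 is racemic and is removed in step 2.

**Route**

Step 1
Reactants: 1 neryl acetate
Product: 2 (2Z)-6,7-epoxy-3,7-dimethyloct-2-en-1-yl acetate
Conditions: mCPBA (1.0 equiv), CH2Cl2, −10 → 0 °C
Reagents that add atoms: mCPBA OOC(=O)c1cccc(Cl)c1
Why: Prilezhaev epoxidation should take the electron-rich C6=C7 alkene, because the C2=C3 alkene is deactivated by the allylic acetate; the new oxirane centre is of no consequence.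

Step 2
Reactants: 2 (2Z)-6,7-epoxy-3,7-dimethyloct-2-en-1-yl acetate
Product: 3 (2Z)-3-methyl-6-oxohex-2-en-1-yl acetate
Conditions: H5IO6 (1.1 equiv), THF/H2O, 0 °C → rt
Reagents that add atoms: none
Why: Periodic acid opens the epoxide to the diol and cleaves it (glycol cleavage) to the aldehyde and acetone, under conditions that should leave the allylic acetate and the Z alkene untouched.

Step 3
Reactants: 3 (2Z)-3-methyl-6-oxohex-2-en-1-yl acetate
Product: 4 (2Z)-6,6-dimethoxy-3-methylhex-2-en-1-yl acetate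
Conditions: HC(OMe)3, MeOH, PPTS (cat.), rt
Reagents that add atoms: trimethyl orthoformate COC(OC)OC
Why: Acid-catalysed acetalisation with the orthoformate as water scavenger masks the aldehyde as a dimethyl acetal that tolerates the organolithium and basic steps ahead.

Step 4
Reactants: 4 (2Z)-6,6-dimethoxy-3-methylhex-2-en-1-yl acetate
Product: 5 2-[(2Z)-6,6-dimethoxy-3-methylhex-2-en-1-yl]-4,4,5,5-tetramethyl-1,3,2-dioxaborolane
Conditions: B2pin2, Ni(cod)2 (5 mol%), PCy3 (10 mol%), EtOAc, rt
Reagents that add atoms: bis(pinacolato)diboron CC1(C)OB(OC1(C)C)B1OC(C)(C)C(C)(C)O1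
Why: Nickel-catalysed Miyaura-type borylation of an allylic acetate (oxidative addition, B–B transmetalation, C–B reductive elimination at the unsubstituted allyl terminus) should give the primary allylboronate; the trisubstituted terminus does not equilibrate quickly, so the Z geometry should be kept.

Step 5
Reactants: 6 pent-4-yn-1-ol; 7 2,4,6-triisopropylbenzoic acid
Product: 8 pent-4-yn-1-yl 2,4,6-triisopropylbenzoate
Conditions: PPh3, DIAD, THF, 0 °C → rt
Reagents that add atoms: none
Why: Mitsunobu esterification of a primary alcohol is the standard entry to hindered TIB esters, which direct and survive α-lithiation.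

Step 6
Reactants: 8 pent-4-yn-1-yl 2,4,6-triisopropylbenzoate
Product: 11 (4E)-7-hydroxy-4-methylhept-4-en-1-yl 2,4,6-triisopropylbenzoate, via alkenylalane 9 (not isolated), via lithium alanate 10 (not isolated)
Conditions: AlMe3, Cp2ZrCl2 (cat.), CH2Cl2, 0 °C → rt; evaporate, hexane/THF; n-BuLi, −78 → 0 °C; ethylene oxide, −30 °C → rt; aqueous work-up
Reagents that add atoms: trimethylaluminium C[Al](C)C; ethylene oxide C1CO1
Why: Zirconium-catalysed syn-methylalumination (Negishi carboalumination) puts Me on the internal and Al on the terminal alkyne carbon, which fixes the E geometry, and the alanate made with n-BuLi should transfer the alkenyl group to ethylene oxide with retention while the hindered benzoate is not attacked.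

Step 7
Reactants: 11 (4E)-7-hydroxy-4-methylhept-4-en-1-yl 2,4,6-triisopropylbenzoate
Product: 12 (4E)-7-[(tert-butyldimethylsilyl)oxy]-4-methylhept-4-en-1-yl 2,4,6-triisopropylbenzoate
Conditions: TBSCl, imidazole, DMF, rt
Reagents that add atoms: TBSCl CC(C)(C)[Si](C)(C)Cl
Why: Standard silylation of a primary alcohol gives an ether that should survive s-BuLi, the alkenyllithium and iodine/methoxide.

Step 8
Reactants: 13 4-methylpent-3-en-1-ol
Product: 14 4-methylpent-3-enal
Conditions: Dess–Martin periodinane, CH2Cl2, 0 °C → rt; filtered solution used at once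
Reagents that add atoms: none
Why: Dess–Martin oxidation is mild enough to give the β,γ-unsaturated aldehyde without migration of the alkene into conjugation.

Step 9
Reactants: 14 4-methylpent-3-enal; 15 ethyltriphenylphosphonium iodide
Product: 19 (2Z)-2-iodo-6-methylhepta-2,5-diene, via ethylidene ylide 16 (not isolated), via iodoethylphosphonium iodide 17 (not isolated), via iodo ylide 18 (not isolated)
Conditions: 15, n-BuLi, THF, rt; I2, −78 °C; NaHMDS, −20 °C; then 14, −78 °C → rt
Reagents that add atoms: iodine II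
Why: Wittig olefination with the α-iodoethylidene ylide (Stork–Zhao type) is kinetically Z-selective, so iodine should end up cis to the chain, and at −78 °C olefination should outrun enolisation of the aldehyde.

Step 10
Reactants: 12 (4E)-7-[(tert-butyldimethylsilyl)oxy]-4-methylhept-4-en-1-yl 2,4,6-triisopropylbenzoate; 5 2-[(2Z)-6,6-dimethoxy-3-methylhex-2-en-1-yl]-4,4,5,5-tetramethyl-1,3,2-dioxaborolane
Product: 22 tert-butyl{[(3E,7R,9Z)-13,13-dimethoxy-4,10-dimethyl-7-(4,4,5,5-tetramethyl-1,3,2-dioxaborolan-2-yl)trideca-3,9-dien-1-yl]oxy}dimethylsilane, via lithiated benzoate 20 (not isolated), via allylboronate complex 21 (not isolated)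
Conditions: s-BuLi, (−)-sparteine, Et2O, −78 °C, 5 h; then 5, −78 °C, 1 h; then 35 °C, 16 h
Reagents that add atoms: none
Why: In this lithiation–borylation, s-BuLi/(−)-sparteine removes the pro-S α-proton of the benzoate, the configurationally stable carbenoid adds to boron with retention, and the allyl group then shifts 1,2 with inversion as the benzoate leaves (Matteson-type rearrangement), which should set C8 as R under reagent control.

Step 11
Reactants: 22 tert-butyl{[(3E,7R,9Z)-13,13-dimethoxy-4,10-dimethyl-7-(4,4,5,5-tetramethyl-1,3,2-dioxaborolan-2-yl)trideca-3,9-dien-1-yl]oxy}dimethylsilane; 19 (2Z)-2-iodo-6-methylhepta-2,5-diene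
Product: 26 tert-butyl{[(3E,7R,9Z)-13,13-dimethoxy-4,10-dimethyl-7-[(2E)-6-methylhepta-2,5-dien-2-yl]trideca-3,9-dien-1-yl]oxy}dimethylsilane, via alkenyllithium 23 (not isolated), via alkenylboronate complex 24 (not isolated), via iodoboronic ester 25 (not isolated)
Conditions: 19, t-BuLi (2 equiv per 19), THF, −78 °C; add to 22, THF, −78 °C; I2, MeOH, −78 °C; NaOMe, MeOH, −78 °C → rt
Reagents that add atoms: none
Why: Iodine–lithium exchange gives the (Z)-alkenyllithium with retention, it adds to boron to give the tetracoordinate boronate, iodine forms an iodonium ion on the electron-rich alkenyl group and triggers the 1,2-shift of C8 from boron to C2' anti to the new C–I bond, and methoxide then induces anti elimination of boron and iodide. The closest known reaction type is the Zweifel olefination of a secondary alkyl pinacol boronic ester with a 1,2-disubstituted alkenyllithium, which formally unites two nucleophilic carbons on boron with iodine as the oxidant. No ring is closed in this step. No new stereocentre is made: the migrating carbon C8 keeps its configuration, so the R centre from step 10 is transferred, and the E geometry of C2'=C3' follows from anti-migration/anti-elimination, which inverts the alkenyl geometry and is the reason for using the Z iodide. The step needs iodine to attack only the alkenylboronate in the presence of three other trisubstituted alkenes, and the alkyl group rather than a pinacol oxygen to migrate; the anionic alkenylboronate is far more nucleophilic than a neutral alkene at −78 °C, and carbon migrates in preference to alkoxy in pinacol boronates.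

Step 12
Reactants: 26 tert-butyl{[(3E,7R,9Z)-13,13-dimethoxy-4,10-dimethyl-7-[(2E)-6-methylhepta-2,5-dien-2-yl]trideca-3,9-dien-1-yl]oxy}dimethylsilane
Product: 27 (3E,7R,9Z)-13,13-dimethoxy-4,10-dimethyl-7-[(2E)-6-methylhepta-2,5-dien-2-yl]trideca-3,9-dien-1-ol
Conditions: TBAF, THF, 0 °C → rt
Reagents that add atoms: none
Why: Fluoride-mediated desilylation should free the primary alcohol without touching the acetal or the alkenes.

Step 13
Reactants: 27 (3E,7R,9Z)-13,13-dimethoxy-4,10-dimethyl-7-[(2E)-6-methylhepta-2,5-dien-2-yl]trideca-3,9-dien-1-ol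
Product: 28 (4Z,7R,10E)-13-iodo-1,1-dimethoxy-4,10-dimethyl-7-[(2E)-6-methylhepta-2,5-dien-2-yl]trideca-4,10-diene
Conditions: I2, PPh3, imidazole, CH2Cl2, 0 °C
Reagents that add atoms: iodine II
Why: Appel-type iodination of a primary alcohol under imidazole-buffered conditions should spare the acetal and the skipped diene.

Step 14
Reactants: 28 (4Z,7R,10E)-13-iodo-1,1-dimethoxy-4,10-dimethyl-7-[(2E)-6-methylhepta-2,5-dien-2-yl]trideca-4,10-diene; 29 triethyl phosphonoacetate
Product: 30 ethyl (5E,9R,11Z)-2-(diethoxyphosphoryl)-15,15-dimethoxy-6,12-dimethyl-9-[(2E)-6-methylhepta-2,5-dien-2-yl]pentadeca-5,11-dienoate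
Conditions: NaH, 29 (excess), THF/DMF, 0 → 60 °C
Reagents that add atoms: none
Why: SN2 C-alkylation of the soft sodium phosphonoacetate anion by the primary iodide should be favoured over E2, and the excess of phosphonate limits double alkylation.

Step 15
Reactants: 30 ethyl (5E,9R,11Z)-2-(diethoxyphosphoryl)-15,15-dimethoxy-6,12-dimethyl-9-[(2E)-6-methylhepta-2,5-dien-2-yl]pentadeca-5,11-dienoate
Product: 31 ethyl (5E,9R,11Z)-2-(diethoxyphosphoryl)-6,12-dimethyl-9-[(2E)-6-methylhepta-2,5-dien-2-yl]-15-oxopentadeca-5,11-dienoate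
Conditions: TsOH·H2O (cat.), acetone/H2O, rt
Reagents that add atoms: water O
Why: Mild acid-catalysed acetal hydrolysis should free the aldehyde under conditions too weak to protonate the trisubstituted alkenes.

Step 16
Reactants: 31 ethyl (5E,9R,11Z)-2-(diethoxyphosphoryl)-6,12-dimethyl-9-[(2E)-6-methylhepta-2,5-dien-2-yl]-15-oxopentadeca-5,11-dienoate
Product: 32 ethyl (1E,5Z,8R,11E)-5,11-dimethyl-8-[(2E)-6-methylhepta-2,5-dien-2-yl]cyclotetradeca-1,5,11-triene-1-carboxylate
Conditions: LiCl, DBU, MeCN, rt, slow addition of 31 (syringe pump) to about 1 mM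
Reagents that add atoms: none
Why: Intramolecular Horner–Wadsworth–Emmons olefination under Masamune–Roush conditions at high dilution should close the 14-membered ring, and the intrinsic preference for the ester trans to the C3 chain coincides with the ring-cis arrangement of C3 and C14 that the macrocycle accommodates easily.

Step 17
Reactants: 32 ethyl (1E,5Z,8R,11E)-5,11-dimethyl-8-[(2E)-6-methylhepta-2,5-dien-2-yl]cyclotetradeca-1,5,11-triene-1-carboxylate
Product: 33 [(1E,5Z,8R,11E)-5,11-dimethyl-8-[(2E)-6-methylhepta-2,5-dien-2-yl]cyclotetradeca-1,5,11-trien-1-yl]methanol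
Conditions: DIBAL-H, CH2Cl2, −78 °C; Rochelle salt work-up
Reagents that add atoms: none
Why: DIBAL-H 1,2-reduction of the conjugated ester should give the allylic alcohol and leave the isolated alkenes and the C8 centre untouched.

**Compound list**

1 | neryl acetate, (2Z)-3,7-dimethylocta-2,6-dien-1-yl acetate | CC(=O)OC/C=C(/C)CCC=C(C)C | starting material
2 | (2Z)-6,7-epoxy-3,7-dimethyloct-2-en-1-yl acetate (racemic at the oxirane CH) | CC(=O)OC/C=C(/C)CCC1OC1(C)C | intermediate
3 | (2Z)-3-methyl-6-oxohex-2-en-1-yl acetate | CC(=O)OC/C=C(/C)CCC=O | intermediate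
4 | (2Z)-6,6-dimethoxy-3-methylhex-2-en-1-yl acetate | CC(=O)OC/C=C(/C)CCC(OC)OC | intermediate
5 | 2-[(2Z)-6,6-dimethoxy-3-methylhex-2-en-1-yl]-4,4,5,5-tetramethyl-1,3,2-dioxaborolane | COC(OC)CC/C(C)=C\CB1OC(C)(C)C(C)(C)O1 | intermediate
6 | pent-4-yn-1-ol | C#CCCCO | starting material
7 | 2,4,6-triisopropylbenzoic acid | CC(C)c1cc(C(C)C)c(C(=O)O)c(C(C)C)c1 | starting material
8 | pent-4-yn-1-yl 2,4,6-triisopropylbenzoate | C#CCCCOC(=O)c1c(C(C)C)cc(C(C)C)cc1C(C)C | intermediate
9 | dimethyl[(1E)-2-methyl-5-(2,4,6-triisopropylbenzoyloxy)pent-1-en-1-yl]alane | C[Al](C)/C=C(\C)CCCOC(=O)c1c(C(C)C)cc(C(C)C)cc1C(C)C | intermediate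
10 | lithium butyl(dimethyl)[(1E)-2-methyl-5-(2,4,6-triisopropylbenzoyloxy)pent-1-en-1-yl]aluminate | [Li+].CCCC[Al-](C)(C)/C=C(\C)CCCOC(=O)c1c(C(C)C)cc(C(C)C)cc1C(C)C | intermediate
11 | (4E)-7-hydroxy-4-methylhept-4-en-1-yl 2,4,6-triisopropylbenzoate | OCC/C=C(\C)CCCOC(=O)c1c(C(C)C)cc(C(C)C)cc1C(C)C | intermediate
12 | (4E)-7-[(tert-butyldimethylsilyl)oxy]-4-methylhept-4-en-1-yl 2,4,6-triisopropylbenzoate | CC(C)(C)[Si](C)(C)OCC/C=C(\C)CCCOC(=O)c1c(C(C)C)cc(C(C)C)cc1C(C)C | intermediate
13 | 4-methylpent-3-en-1-ol | CC(C)=CCCO | starting material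
14 | 4-methylpent-3-enal | CC(C)=CCC=O | intermediate
15 | ethyltriphenylphosphonium iodide | CC[P+](c1ccccc1)(c1ccccc1)c1ccccc1.[I-] | starting material
16 | ethylidenetriphenylphosphorane | CC=P(c1ccccc1)(c1ccccc1)c1ccccc1 | intermediate
17 | (1-iodoethyl)triphenylphosphonium iodide | CC(I)[P+](c1ccccc1)(c1ccccc1)c1ccccc1.[I-] | intermediate
18 | (1-iodoethylidene)triphenylphosphorane | CC(I)=P(c1ccccc1)(c1ccccc1)c1ccccc1 | intermediate
19 | (2Z)-2-iodo-6-methylhepta-2,5-diene | CC(C)=CC/C=C(/C)I | intermediate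
20 | (1S,4E)-7-[(tert-butyldimethylsilyl)oxy]-1-lithio-4-methylhept-4-en-1-yl 2,4,6-triisopropylbenzoate (sparteine complex) | [Li][C@H](OC(=O)c1c(C(C)C)cc(C(C)C)cc1C(C)C)CC/C(C)=C/CCO[Si](C)(C)C(C)(C)C | intermediate
21 | lithium pinacol boronate carrying the (Z)-allyl group of 5 and the (S)-α-benzoyloxyalkyl group of 20 on boron | [Li+].COC(OC)CC/C(C)=C\C[B-]1(OC(C)(C)C(C)(C)O1)[C@H](OC(=O)c1c(C(C)C)cc(C(C)C)cc1C(C)C)CC/C(C)=C/CCO[Si](C)(C)C(C)(C)C | intermediate
22 | tert-butyl{[(3E,7R,9Z)-13,13-dimethoxy-4,10-dimethyl-7-(4,4,5,5-tetramethyl-1,3,2-dioxaborolan-2-yl)trideca-3,9-dien-1-yl]oxy}dimethylsilane | COC(OC)CC/C(C)=C\C[C@H](B1OC(C)(C)C(C)(C)O1)CC/C(C)=C/CCO[Si](C)(C)C(C)(C)C | intermediate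
23 | [(2E)-6-methylhepta-2,5-dien-2-yl]lithium | CC(C)=CC/C=C(/C)[Li] | intermediate
24 | lithium pinacol boronate carrying the (R)-secondary alkyl group of 22 and the (Z)-alkenyl group of 23 on boron | [Li+].COC(OC)CC/C(C)=C\C[C@H]([B-]1(OC(C)(C)C(C)(C)O1)/C(C)=C\CC=C(C)C)CC/C(C)=C/CCO[Si](C)(C)C(C)(C)C | intermediate
25 | β-iodo tertiary pinacol boronic ester from anti addition of C8 and iodine across the alkenyl group (both anti adducts, C8 R) | COC(OC)CC/C(C)=C\C[C@H](C(C)(B1OC(C)(C)C(C)(C)O1)C(I)CC=C(C)C)CC/C(C)=C/CCO[Si](C)(C)C(C)(C)C | intermediate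
26 | tert-butyl{[(3E,7R,9Z)-13,13-dimethoxy-4,10-dimethyl-7-[(2E)-6-methylhepta-2,5-dien-2-yl]trideca-3,9-dien-1-yl]oxy}dimethylsilane | COC(OC)CC/C(C)=C\C[C@H](/C(C)=C/CC=C(C)C)CC/C(C)=C/CCO[Si](C)(C)C(C)(C)C | intermediate
27 | (3E,7R,9Z)-13,13-dimethoxy-4,10-dimethyl-7-[(2E)-6-methylhepta-2,5-dien-2-yl]trideca-3,9-dien-1-ol | COC(OC)CC/C(C)=C\C[C@H](/C(C)=C/CC=C(C)C)CC/C(C)=C/CCO | intermediate
28 | (4Z,7R,10E)-13-iodo-1,1-dimethoxy-4,10-dimethyl-7-[(2E)-6-methylhepta-2,5-dien-2-yl]trideca-4,10-diene | COC(OC)CC/C(C)=C\C[C@H](/C(C)=C/CC=C(C)C)CC/C(C)=C/CCI | intermediate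
29 | triethyl phosphonoacetate | CCOC(=O)CP(=O)(OCC)OCC | starting material
30 | ethyl (5E,9R,11Z)-2-(diethoxyphosphoryl)-15,15-dimethoxy-6,12-dimethyl-9-[(2E)-6-methylhepta-2,5-dien-2-yl]pentadeca-5,11-dienoate (both C2 epimers) | COC(OC)CC/C(C)=C\C[C@H](/C(C)=C/CC=C(C)C)CC/C(C)=C/CCC(C(=O)OCC)P(=O)(OCC)OCC | intermediate
31 | ethyl (5E,9R,11Z)-2-(diethoxyphosphoryl)-6,12-dimethyl-9-[(2E)-6-methylhepta-2,5-dien-2-yl]-15-oxopentadeca-5,11-dienoate (both C2 epimers) | O=CCC/C(C)=C\C[C@H](/C(C)=C/CC=C(C)C)CC/C(C)=C/CCC(C(=O)OCC)P(=O)(OCC)OCC | intermediate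
32 | ethyl (1E,5Z,8R,11E)-5,11-dimethyl-8-[(2E)-6-methylhepta-2,5-dien-2-yl]cyclotetradeca-1,5,11-triene-1-carboxylate | CC(C)=CC/C=C(\C)[C@H]1C/C=C(/C)CC/C=C(/C(=O)OCC)CC/C=C(\C)CC1 | intermediate
33 | [(1E,5Z,8R,11E)-5,11-dimethyl-8-[(2E)-6-methylhepta-2,5-dien-2-yl]cyclotetradeca-1,5,11-trien-1-yl]methanol | CC(C)=CC/C=C(\C)[C@H]1C/C=C(/C)CC/C=C(/CO)CC/C=C(\C)CC1 | target

**Count and risks**

Total step count: 17. Longest linear sequence: 12 steps (steps 1–4, then 10–17).

Step 11. What may go wrong: slow or reversible formation of the boronate from a secondary boronic ester and an alkenyllithium substituted at both alkene carbons; proton transfer from the doubly allylic CH2 to the alkenyllithium; iodination at another alkene. The fallback sets out from 22 and returns at 26. It keeps the stereoretentive shift but uses the smallest alkenyl partner and builds the alkene afterwards. Compound 22 is treated with 1-bromovinyllithium (vinyl bromide, LDA, THF/Et2O, −110 °C) and then I2/MeOH to give the 2-bromoalkene F1 in a Zweifel-type coupling. LDA dehydrobrominates it to the terminal alkyne F2 (deborylative alkynylation, retention at C8). Zirconium-catalysed syn-methylalumination of F2 (AlMe3, Cp2ZrCl2, CH2Cl2, short contact at low temperature to spare the acetal) gives the (E)-alkenylalane F3. This is coupled in the same flask with 1-chloro-3-methylbut-2-ene under Pd(PPh3)4 catalysis at the unsubstituted allyl terminus to give 26.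

Step 16. What may go wrong: intermolecular olefination to dimers and oligomers in competition with ring closure; leakage to the other enoate geometry at the α-branched phosphonate. The fallback sets out from 28 and returns at 32. It closes the ring by an aldol-type C–C bond formation followed by elimination. Compound 28 alkylates the lithium enolate of ethyl acetate (LDA, THF/DMPU, −78 °C) to give the ester F4. Enolate bromination (LDA, then CBr4) gives the α-bromo ester F5, and acetal hydrolysis as in step 15 gives the bromo aldehyde F6. SmI2 (THF, high dilution) closes the ring by an intramolecular Reformatsky reaction to the β-hydroxy ester F7. Mesylation (MsCl, Et3N) gives the mesylate F8, and DBU-induced elimination should give the conjugated ester 32 under thermodynamic control.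

Step 6. What may go wrong: complexation of the aluminium and zirconium reagents by the ester carbonyl, which stalls carbometalation; sluggish alkenyl transfer from the alanate to the epoxide. The fallback sets out from 6 and returns at 11. It runs the methylalumination on the free alcohol and adds the two-carbon unit by cross-coupling. Compound 6 with AlMe3/Cp2ZrCl2, then I2, gives the (E)-iodoalkenol F9. Mitsunobu esterification with 7 gives the iodoalkenyl benzoate F10. Suzuki–Miyaura coupling with potassium vinyltrifluoroborate (PdCl2(dppf), Cs2CO3, THF/H2O) gives the diene F11. 9-BBN hydroboration of the terminal vinyl group and NaOH/H2O2 oxidation give 11.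

Further compounds
F1 | step 11 | tert-butyl{[(3E,7R,9Z)-7-(1-bromoethenyl)-13,13-dimethoxy-4,10-dimethyltrideca-3,9-dien-1-yl]oxy}dimethylsilane | COC(OC)CC/C(C)=C\C[C@H](C(Br)=C)CC/C(C)=C/CCO[Si](C)(C)C(C)(C)C
F2 | step 11 | tert-butyl{[(3E,7R,9Z)-7-ethynyl-13,13-dimethoxy-4,10-dimethyltrideca-3,9-dien-1-yl]oxy}dimethylsilane | COC(OC)CC/C(C)=C\C[C@H](C#C)CC/C(C)=C/CCO[Si](C)(C)C(C)(C)C
F3 | step 11 | (E)-alkenyl(dimethyl)alane from methylalumination of F2 (Al on the terminal carbon, cis to the new methyl) | COC(OC)CC/C(C)=C\C[C@H](/C(C)=C/[Al](C)C)CC/C(C)=C/CCO[Si](C)(C)C(C)(C)C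
F4 | step 16 | ethyl (5E,9R,11Z)-15,15-dimethoxy-6,12-dimethyl-9-[(2E)-6-methylhepta-2,5-dien-2-yl]pentadeca-5,11-dienoate | COC(OC)CC/C(C)=C\C[C@H](/C(C)=C/CC=C(C)C)CC/C(C)=C/CCCC(=O)OCC
F5 | step 16 | ethyl (5E,9R,11Z)-2-bromo-15,15-dimethoxy-6,12-dimethyl-9-[(2E)-6-methylhepta-2,5-dien-2-yl]pentadeca-5,11-dienoate (both C2 epimers) | COC(OC)CC/C(C)=C\C[C@H](/C(C)=C/CC=C(C)C)CC/C(C)=C/CCC(Br)C(=O)OCC
F6 | step 16 | ethyl (5E,9R,11Z)-2-bromo-6,12-dimethyl-9-[(2E)-6-methylhepta-2,5-dien-2-yl]-15-oxopentadeca-5,11-dienoate (both C2 epimers) | O=CCC/C(C)=C\C[C@H](/C(C)=C/CC=C(C)C)CC/C(C)=C/CCC(Br)C(=O)OCC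
F7 | step 16 | ethyl (5Z,8R,11E)-2-hydroxy-5,11-dimethyl-8-[(2E)-6-methylhepta-2,5-dien-2-yl]cyclotetradeca-5,11-diene-1-carboxylate (diastereomers at C1 and C2) | CC(C)=CC/C=C(\C)[C@H]1C/C=C(/C)CCC(O)C(C(=O)OCC)CC/C=C(\C)CC1
F8 | step 16 | methanesulfonate of F7 | CC(C)=CC/C=C(\C)[C@H]1C/C=C(/C)CCC(OS(C)(=O)=O)C(C(=O)OCC)CC/C=C(\C)CC1
F9 | step 6 | (4E)-5-iodo-4-methylpent-4-en-1-ol | OCCC/C(C)=C/I
F10 | step 6 | (4E)-5-iodo-4-methylpent-4-en-1-yl 2,4,6-triisopropylbenzoate | I/C=C(\C)CCCOC(=O)c1c(C(C)C)cc(C(C)C)cc1C(C)C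
F11 | step 6 | (4E)-4-methylhepta-4,6-dien-1-yl 2,4,6-triisopropylbenzoate | C=C/C=C(\C)CCCOC(=O)c1c(C(C)C)cc(C(C)C)cc1C(C)C
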